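**Plan**

- Atom labels (target): dihydropyran C1(OAc)–O2–C3H=C4–C5H–C9H; lactone C4–C6H–O–C7(=O)–C8H2–C5. Retrosynthesis: O2 is taken out of the C1–O2–C3 unit (Criegee/Hock oxygen insertion run backwards) to give the cyclopent-2-enyl hydroperoxide 24 with a C1–C3 bond; then C1–OOH to C1–OH; then the lactone C7–O bond and C4–C6 (Nozaki–Hiyama–Kishi); then C5–C8 and C9–alkenyl (three-component coupling on a 4-silyloxycyclopentenone).
- Enabling feature: O2 sits between an sp3 carbon carrying an acyloxy group (C1) and the vinylic carbon C3 of the C3=C4 bond, so the ring is a cyclopent-2-enyl unit with one inserted oxygen. A 1,2-shift of C3 from C1 to a peroxide oxygen gives exactly this oxocarbenium/enol ether array, which acetate caps.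
- Forward order: side-chain aldehyde 7 (steps 1–5) and alkenyl bromide 11 (step 6); cyclopentanone 17 (step 7); enol triflate, C4–C6 bond and δ-lactone ring (steps 8–10); C1–OH to C1–OOH (step 11); ring expansion of the five-membered carbocycle to the six-membered oxacycle as the last step (step 12).
- Stereochemistry: C9 and C5 from the silyloxy stereocentre of (S)-enone 12 (anti addition, then anti alkylation); C6 from ligand-controlled addition to aldehyde 7; the (E)-alkene from the Wittig reaction; C1 in step 12, anti to the C9 chain. The silyloxy carbon itself becomes C1 and loses its configuration on the way.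

Key step: step 12

Remark: C1 of 23–25 becomes planar in step 12, so its configuration is immaterial; these compounds are drawn with the oxygen trans to the C9 chain, and the C1 epimer would serve equally.

**Route**

Step 1
Reactants: 1 3-[(tert-butyldimethylsilyl)oxy]propanal; 2 ethyl 2-(triphenyl-λ5-phosphanylidene)propanoate
Product: 3 ethyl (2E)-5-[(tert-butyldimethylsilyl)oxy]-2-methylpent-2-enoate
Conditions: CH2Cl2, rt
Reagents that add atoms: none
Why: Wittig olefination of an unbranched aldehyde with a stabilised α-methyl ylide should be reliably E-selective, which sets the trisubstituted (E)-alkene of the C6 side chain.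

Step 2
Reactants: 3 ethyl (2E)-5-[(tert-butyldimethylsilyl)oxy]-2-methylpent-2-enoate
Product: 4 (2E)-5-[(tert-butyldimethylsilyl)oxy]-2-methylpent-2-en-1-ol
Conditions: DIBAL-H (2.3 equiv), CH2Cl2, −78 °C; aq. Rochelle salt
Reagents that add atoms: none
Why: 1,2-reduction of the enoate by DIBAL-H should give the allylic alcohol without touching the alkene geometry or the silyl ether.

Step 3
Reactants: 4 (2E)-5-[(tert-butyldimethylsilyl)oxy]-2-methylpent-2-en-1-ol
Product: 5 (2E)-5-[(tert-butyldimethylsilyl)oxy]-2-methylpent-2-en-1-yl acetate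
Conditions: Ac2O, pyridine, DMAP (cat.), CH2Cl2, 0 °C → rt
Reagents that add atoms: acetic anhydride, CC(=O)OC(C)=O
Why: DMAP-catalysed acylation of a primary allylic alcohol installs the side-chain acetate of the target at the outset.

Step 4
Reactants: 5 (2E)-5-[(tert-butyldimethylsilyl)oxy]-2-methylpent-2-en-1-yl acetate
Product: 6 (2E)-5-hydroxy-2-methylpent-2-en-1-yl acetate
Conditions: HF·pyridine, THF, 0 °C → rt
Reagents that add atoms: none
Why: fluoride-mediated desilylation of the primary TBS ether under non-basic conditions should leave the acetate in place.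

Step 5
Reactants: 6 (2E)-5-hydroxy-2-methylpent-2-en-1-yl acetate
Product: 7 (2E)-2-methyl-5-oxopent-2-en-1-yl acetate
Conditions: Dess–Martin periodinane, NaHCO3, CH2Cl2, 0 °C; used at once
Reagents that add atoms: none
Why: Dess–Martin oxidation under buffered, non-basic conditions should deliver the β,γ-unsaturated aldehyde without migration of the double bond into conjugation.

Step 6
Reactants: 8 2-(2-bromoethyl)-2-methyl-1,3-dioxolane; 9 2,3-dibromoprop-1-ene
Product: 11 2-(4-bromopent-4-en-1-yl)-2-methyl-1,3-dioxolane, via Grignard reagent 10 (not isolated)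
Conditions: Mg, THF, 25 °C; then 9, CuI (5 mol%), THF, −20 → 0 °C
Reagents that add atoms: none
Why: Grignard formation followed by copper-catalysed allylic substitution at the allylic C–Br bond of 9 (SN2 and SN2′ give the same product) should leave the vinylic bromide untouched.

Step 7
Reactants: 11 2-(4-bromopent-4-en-1-yl)-2-methyl-1,3-dioxolane; 12 (S)-4-[(tert-butyldimethylsilyl)oxy]cyclopent-2-en-1-one; 13 methyl bromoacetate
Product: 17 methyl 2-[(1S,2R,3S)-3-[(tert-butyldimethylsilyl)oxy]-2-[5-(2-methyl-1,3-dioxolan-2-yl)pent-1-en-2-yl]-5-oxocyclopentyl]acetate, via alkenyllithium 14 (not isolated), via lithium alkenyldimethylzincate 15 (not isolated), via zinc enolate 16 (not isolated)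
Conditions: 11, t-BuLi (2 equiv), Et2O, −78 °C; Me2Zn, THF, −78 → 0 °C; 12, −78 °C; HMPA, 13, −78 → −40 °C; aq. NH4Cl
Reagents that add atoms: none
Why: three-component coupling (conjugate addition of the alkenylzincate, then enolate alkylation) in which the alkenyl group adds anti to the silyloxy group (sets C9) and the regiodefined, non-equilibrating zinc enolate is alkylated anti to the new C9 substituent (sets C5).

Step 8
Reactants: 17 methyl 2-[(1S,2R,3S)-3-[(tert-butyldimethylsilyl)oxy]-2-[5-(2-methyl-1,3-dioxolan-2-yl)pent-1-en-2-yl]-5-oxocyclopentyl]acetate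
Product: 19 methyl 2-[(1S,4R,5R)-4-[(tert-butyldimethylsilyl)oxy]-5-[5-(2-methyl-1,3-dioxolan-2-yl)pent-1-en-2-yl]-2-[(trifluoromethanesulfonyl)oxy]cyclopent-2-en-1-yl]acetate, via potassium enolate 18 (not isolated)
Conditions: KHMDS, THF, −78 °C; PhNTf2, −78 → −20 °C
Reagents that add atoms: N-phenylbis(trifluoromethanesulfonimide), O=S(=O)(N(c1ccccc1)S(=O)(=O)C(F)(F)F)C(F)(F)F
Why: kinetic deprotonation at the less hindered ring CH2 (C3) and O-triflation of the enolate places the C3=C4 double bond, the low temperature holding back β-elimination of the silyloxy group.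

Step 9
Reactants: 19 methyl 2-[(1S,4R,5R)-4-[(tert-butyldimethylsilyl)oxy]-5-[5-(2-methyl-1,3-dioxolan-2-yl)pent-1-en-2-yl]-2-[(trifluoromethanesulfonyl)oxy]cyclopent-2-en-1-yl]acetate; 7 (2E)-2-methyl-5-oxopent-2-en-1-yl acetate
Product: 21 methyl 2-[(1S,4S,5R)-2-[(1S,3E)-5-(acetyloxy)-1-hydroxy-4-methylpent-3-en-1-yl]-4-[(tert-butyldimethylsilyl)oxy]-5-[5-(2-methyl-1,3-dioxolan-2-yl)pent-1-en-2-yl]cyclopent-2-en-1-yl]acetate, via alkenylchromium(III) species 20 (not isolated)
Conditions: CrCl2 (4 equiv), chiral 2-(2-sulfonamidoaryl)oxazoline ligand (4.4 equiv, the enantiomer that directs Re-face addition), Et3N, THF, rt; NiCl2 (2 mol%), 19, 7 (1.5 equiv), rt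
Reagents that add atoms: none
Why: asymmetric Nozaki–Hiyama–Kishi reaction, in which nickel inserts into the alkenyl triflate, the alkenyl group passes to chromium(III) and adds only to the aldehyde, the chromium-bound ligand directing attack to the Re face of 7 so that C6 should be formed as (S).

Step 10
Reactants: 21 methyl 2-[(1S,4S,5R)-2-[(1S,3E)-5-(acetyloxy)-1-hydroxy-4-methylpent-3-en-1-yl]-4-[(tert-butyldimethylsilyl)oxy]-5-[5-(2-methyl-1,3-dioxolan-2-yl)pent-1-en-2-yl]cyclopent-2-en-1-yl]acetate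
Product: 23 (2E)-4-[(1S,4aS,5R,6S)-6-hydroxy-3-oxo-5-(6-oxohept-1-en-2-yl)-1,3,4,4a,5,6-hexahydrocyclopenta[c]pyran-1-yl]-2-methylbut-2-en-1-yl acetate, via deprotected hydroxy ester 22 (not isolated)
Conditions: 48% aq. HF, MeCN, 0 °C → rt; then PPTS (cat.), PhMe, 50 °C
Reagents that add atoms: water, O
Why: aqueous HF removes the silyl ether and hydrolyses the dioxolane, and acid-catalysed intramolecular transesterification of the δ-hydroxy ester (6-exo-trig) closes the lactone with C6 unchanged because only the acyl C–O bond is exchanged.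

Step 11
Reactants: 23 (2E)-4-[(1S,4aS,5R,6S)-6-hydroxy-3-oxo-5-(6-oxohept-1-en-2-yl)-1,3,4,4a,5,6-hexahydrocyclopenta[c]pyran-1-yl]-2-methylbut-2-en-1-yl acetate
Product: 24 (2E)-4-[(1S,4aS,5R,6S)-6-hydroperoxy-3-oxo-5-(6-oxohept-1-en-2-yl)-1,3,4,4a,5,6-hexahydrocyclopenta[c]pyran-1-yl]-2-methylbut-2-en-1-yl acetate
Conditions: H2O2 (anhydrous, ca. 2 M in Et2O, 10 equiv), CSA (10 mol%), Et2O/CH2Cl2, 0 °C
Reagents that add atoms: hydrogen peroxide, OO
Why: acid-catalysed SN1 perhydrolysis of an allylic alcohol, in which the C1–C3–C4 allyl cation should be captured by the large excess of H2O2 at the less hindered secondary terminus C1 so that the more substituted C3=C4 alkene remains.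

Step 12
Reactants: 24 (2E)-4-[(1S,4aS,5R,6S)-6-hydroperoxy-3-oxo-5-(6-oxohept-1-en-2-yl)-1,3,4,4a,5,6-hexahydrocyclopenta[c]pyran-1-yl]-2-methylbut-2-en-1-yl acetate
Product: 27 (2E)-4-[(1S,4aS,5R,6R)-6-(acetyloxy)-3-oxo-5-(6-oxohept-1-en-2-yl)-4,4a,5,6-tetrahydro-1H,3H-pyrano[3,4-c]pyran-1-yl]-2-methylbut-2-en-1-yl acetate (target), via trifluoroacetyl perester 25 (not isolated), via anomeric trifluoroacetate 26 (not isolated)
Conditions: (CF3CO)2O (1.1 equiv), 2,6-di-tert-butyl-4-methylpyridine, CH2Cl2, −40 °C; then Bu4NOAc (3 equiv), −40 → 0 °C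
Reagents that add atoms: tetrabutylammonium acetate, CCCC[N+](CCCC)(CCCC)CCCC.CC(=O)[O-]
Why: O-acylation of the hydroperoxide gives the perester 25, whose O–O bond ionises with loss of trifluoroacetate while the vinylic carbon C3 shifts from C1 to the proximal oxygen (Criegee rearrangement, the perester counterpart of the Hock cleavage of allylic hydroperoxides), so that the peroxide oxygen is inserted into the C1–C3 bond and the cyclopentene becomes a cyclic oxocarbenium ion. No ring is closed by cyclisation: the six-membered ring arises from the five-membered one by this 1,2-shift, and ion-pair collapse gives the anomeric trifluoroacetate 26. Acetate then replaces the much better leaving group trifluoroacetate through the same oxocarbenium ion, which should end at the more stable acetate. The new stereocentre C1 is controlled by the C9 substituent: acetate should add to the face of the flattened oxocarbenium ion anti to the branched C9 chain, and reversible ionisation lets the mixture settle on the trans acetate, which can place the acetoxy group axial (anomeric effect). The step needs migration of C3 in preference to C9 and to loss of the C1 hydrogen (Kornblum–DeLaMare elimination to the enone); the π-participation of the alkenyl group gives it the higher migratory aptitude, and the absence of an unhindered amine base during the rearrangement holds back the elimination. No free peracid is present, so the other C=C bonds and the ketone should not be oxidised.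

**Compound list**

1 | 3-[(tert-butyldimethylsilyl)oxy]propanal | O=CCCO[Si](C)(C)C(C)(C)C | starting material
2 | ethyl 2-(triphenyl-λ5-phosphanylidene)propanoate | CCOC(=O)C(C)=P(c1ccccc1)(c1ccccc1)c1ccccc1 | starting material
3 | ethyl (2E)-5-[(tert-butyldimethylsilyl)oxy]-2-methylpent-2-enoate | CCOC(=O)/C(C)=C/CCO[Si](C)(C)C(C)(C)C | intermediate
4 | (2E)-5-[(tert-butyldimethylsilyl)oxy]-2-methylpent-2-en-1-ol | OC/C(C)=C/CCO[Si](C)(C)C(C)(C)C | intermediate
5 | (2E)-5-[(tert-butyldimethylsilyl)oxy]-2-methylpent-2-en-1-yl acetate | CC(=O)OC/C(C)=C/CCO[Si](C)(C)C(C)(C)C | intermediate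
6 | (2E)-5-hydroxy-2-methylpent-2-en-1-yl acetate | CC(=O)OC/C(C)=C/CCO | intermediate
7 | (2E)-2-methyl-5-oxopent-2-en-1-yl acetate | CC(=O)OC/C(C)=C/CC=O | intermediate
8 | 2-(2-bromoethyl)-2-methyl-1,3-dioxolane | CC1(CCBr)OCCO1 | starting material
9 | 2,3-dibromoprop-1-ene | C=C(Br)CBr | starting material
10 | [2-(2-methyl-1,3-dioxolan-2-yl)ethyl]magnesium bromide | CC1(CC[Mg]Br)OCCO1 | intermediate
11 | 2-(4-bromopent-4-en-1-yl)-2-methyl-1,3-dioxolane | C=C(Br)CCCC1(C)OCCO1 | intermediate
12 | (S)-4-[(tert-butyldimethylsilyl)oxy]cyclopent-2-en-1-one | O=C1C=C[C@@H](O[Si](C)(C)C(C)(C)C)C1 | starting material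
13 | methyl bromoacetate | COC(=O)CBr | starting material
14 | [5-(2-methyl-1,3-dioxolan-2-yl)pent-1-en-2-yl]lithium | [Li]C(=C)CCCC1(C)OCCO1 | intermediate
15 | lithium dimethyl[5-(2-methyl-1,3-dioxolan-2-yl)pent-1-en-2-yl]zincate | [Li+].C[Zn-](C)C(=C)CCCC1(C)OCCO1 | intermediate
16 | lithium dimethylzinc enolate of (3R,4S)-4-[(tert-butyldimethylsilyl)oxy]-3-[5-(2-methyl-1,3-dioxolan-2-yl)pent-1-en-2-yl]cyclopentanone | [Li+].C[Zn-](C)OC1=C[C@H](C(=C)CCCC2(C)OCCO2)[C@@H](O[Si](C)(C)C(C)(C)C)C1 | intermediate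
17 | methyl 2-[(1S,2R,3S)-3-[(tert-butyldimethylsilyl)oxy]-2-[5-(2-methyl-1,3-dioxolan-2-yl)pent-1-en-2-yl]-5-oxocyclopentyl]acetate | O=C1C[C@H](O[Si](C)(C)C(C)(C)C)[C@@H](C(=C)CCCC2(C)OCCO2)[C@@H]1CC(=O)OC | intermediate
18 | kinetic potassium enolate of 17 (deprotonated at the ring CH2; stereocentres as in 17) | [K+].[O-]C1=C[C@H](O[Si](C)(C)C(C)(C)C)[C@@H](C(=C)CCCC2(C)OCCO2)[C@@H]1CC(=O)OC | intermediate
19 | methyl 2-[(1S,4R,5R)-4-[(tert-butyldimethylsilyl)oxy]-5-[5-(2-methyl-1,3-dioxolan-2-yl)pent-1-en-2-yl]-2-[(trifluoromethanesulfonyl)oxy]cyclopent-2-en-1-yl]acetate | O=S(=O)(OC1=C[C@H](O[Si](C)(C)C(C)(C)C)[C@@H](C(=C)CCCC2(C)OCCO2)[C@@H]1CC(=O)OC)C(F)(F)F | intermediate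
20 | alkenylchromium(III) dichloride derived from 19 (ligand omitted; stereocentres as in 19) | Cl[Cr](Cl)C1=C[C@H](O[Si](C)(C)C(C)(C)C)[C@@H](C(=C)CCCC2(C)OCCO2)[C@@H]1CC(=O)OC | intermediate
21 | methyl 2-[(1S,4S,5R)-2-[(1S,3E)-5-(acetyloxy)-1-hydroxy-4-methylpent-3-en-1-yl]-4-[(tert-butyldimethylsilyl)oxy]-5-[5-(2-methyl-1,3-dioxolan-2-yl)pent-1-en-2-yl]cyclopent-2-en-1-yl]acetate | COC(=O)C[C@@H]1C([C@@H](O)C/C=C(\C)COC(C)=O)=C[C@H](O[Si](C)(C)C(C)(C)C)[C@H]1C(=C)CCCC2(C)OCCO2 | intermediate
22 | methyl 2-[(1S,4S,5R)-2-[(1S,3E)-5-(acetyloxy)-1-hydroxy-4-methylpent-3-en-1-yl]-4-hydroxy-5-(6-oxohept-1-en-2-yl)cyclopent-2-en-1-yl]acetate | COC(=O)C[C@@H]1C([C@@H](O)C/C=C(\C)COC(C)=O)=C[C@H](O)[C@H]1C(=C)CCCC(C)=O | intermediate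
23 | (2E)-4-[(1S,4aS,5R,6S)-6-hydroxy-3-oxo-5-(6-oxohept-1-en-2-yl)-1,3,4,4a,5,6-hexahydrocyclopenta[c]pyran-1-yl]-2-methylbut-2-en-1-yl acetate | C=C(CCCC(C)=O)[C@@H]1[C@@H](O)C=C2[C@H](C/C=C(\C)COC(C)=O)OC(=O)C[C@H]21 | intermediate
24 | (2E)-4-[(1S,4aS,5R,6S)-6-hydroperoxy-3-oxo-5-(6-oxohept-1-en-2-yl)-1,3,4,4a,5,6-hexahydrocyclopenta[c]pyran-1-yl]-2-methylbut-2-en-1-yl acetate | C=C(CCCC(C)=O)[C@@H]1[C@@H](OO)C=C2[C@H](C/C=C(\C)COC(C)=O)OC(=O)C[C@H]21 | intermediate
25 | trifluoroacetyl perester of 24 (O–O–C(=O)CF3 at the former hydroperoxide carbon; stereocentres as in 24) | C=C(CCCC(C)=O)[C@@H]1[C@@H](OOC(=O)C(F)(F)F)C=C2[C@H](C/C=C(\C)COC(C)=O)OC(=O)C[C@H]21 | intermediate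
26 | (2E)-2-methyl-4-[(1S,4aS,5R,6R)-3-oxo-5-(6-oxohept-1-en-2-yl)-6-[(trifluoroacetyl)oxy]-4,4a,5,6-tetrahydro-1H,3H-pyrano[3,4-c]pyran-1-yl]but-2-en-1-yl acetate | C=C(CCCC(C)=O)[C@@H]1[C@@H](OC(=O)C(F)(F)F)OC=C2[C@H](C/C=C(\C)COC(C)=O)OC(=O)C[C@H]21 | intermediate
27 | (2E)-4-[(1S,4aS,5R,6R)-6-(acetyloxy)-3-oxo-5-(6-oxohept-1-en-2-yl)-4,4a,5,6-tetrahydro-1H,3H-pyrano[3,4-c]pyran-1-yl]-2-methylbut-2-en-1-yl acetate (CNP0120157.1) | C=C(CCCC(C)=O)[C@@H]1[C@@H](OC(C)=O)OC=C2[C@H](C/C=C(\C)COC(C)=O)OC(=O)C[C@H]21 | target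

**Step count and risks**

Total step count: 12. Longest linear sequence: 9 steps (steps 1–5, then 9–12).

Steps most likely to fail:

1. Step 12. The perester may lose the C1 hydrogen instead of rearranging (elimination to the cyclopentenone), the acid-labile enol ether/allylic lactone of the product may ionise, or the capture by acetate may show poor facial selectivity. The fallback sets out from 24 and separates the rearrangement from the acylation. Catalytic trifluoroacetic acid in wet CH2Cl2 at 0 °C (Hock rearrangement, water capturing the oxocarbenium ion) should give the lactol F1. Acetylation of the equilibrating lactol with Ac2O, Et3N and catalytic DMAP at −20 °C, in which the less hindered trans alkoxide should react faster, comes back to the route at 27.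

2. Step 11. The allyl cation may lose a proton to give a cyclopentadiene instead of being captured, or hydrogen peroxide may add to the side-chain ketone under the acidic conditions. The fallback sets out from 23 and avoids Brønsted acid. An Appel reaction (CBr4, PPh3, CH2Cl2, −20 °C) should give the allylic bromide F2. Silver trifluoroacetate-assisted displacement of bromide by anhydrous H2O2 in Et2O at −40 °C comes back to the route at 24.

3. Step 9. The addition to the aldehyde may show poor facial selectivity under ligand control, so that C6 is formed as an epimer mixture. The fallback sets out from 19 and 7 and moves the stereocontrol from C–C bond formation to a reduction. A ligand-free Nozaki–Hiyama–Kishi coupling (CrCl2, NiCl2 cat., DMF) gives 21 as a C6 epimer mixture, and Dess–Martin oxidation gives the enone F3. Corey–Bakshi–Shibata reduction with the (R)-methyl oxazaborolidine and catecholborane in PhMe at −78 °C, the cyclopentenyl group acting as the large substituent, should give the (S)-carbinol and comes back to the route at 21.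

Further compounds
F1 | step 12 | (2E)-4-[(1S,4aS,5R)-6-hydroxy-3-oxo-5-(6-oxohept-1-en-2-yl)-4,4a,5,6-tetrahydro-1H,3H-pyrano[3,4-c]pyran-1-yl]-2-methylbut-2-en-1-yl acetate (lactol, both C6 anomers) | C=C(CCCC(C)=O)[C@@H]1C(O)OC=C2[C@H](C/C=C(\C)COC(C)=O)OC(=O)C[C@H]21
F2 | step 11 | (2E)-4-[(1S,4aS,5R)-6-bromo-3-oxo-5-(6-oxohept-1-en-2-yl)-1,3,4,4a,5,6-hexahydrocyclopenta[c]pyran-1-yl]-2-methylbut-2-en-1-yl acetate (allylic bromide, C6 epimers) | C=C(CCCC(C)=O)[C@@H]1C(Br)C=C2[C@H](C/C=C(\C)COC(C)=O)OC(=O)C[C@H]21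
F3 | step 9 | methyl 2-[(1S,4S,5R)-2-[(3E)-5-(acetyloxy)-4-methylpent-3-enoyl]-4-[(tert-butyldimethylsilyl)oxy]-5-[5-(2-methyl-1,3-dioxolan-2-yl)pent-1-en-2-yl]cyclopent-2-en-1-yl]acetate | COC(=O)C[C@@H]1C(C(=O)C/C=C(\C)COC(C)=O)=C[C@H](O[Si](C)(C)C(C)(C)C)[C@H]1C(=C)CCCC2(C)OCCO2
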